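**Assessment of a direct plan**

A direct plan would build ring A first: protect and geranylate phloroglucinol by directed lithiation, convert the ring in several more operations into the ortho-silylaryl triflate A1, and let the aryne from A1 insert into the C–O bond of a protected cinnamic acid to give the 2'-hydroxychalcone A2.
Ring C would then be closed by an amine–thiourea-catalysed oxa-Michael addition to the protected flavanone A3, and four MOM ethers would be cleaved with warm aqueous HCl in methanol.
Its weakest steps would be: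
- the run-up to A1 (protection, silylation, lithiation, desilylation, bromination, retro-Brook/triflation): six operations that would add only a geranyl group and two leaving groups to a benzene ring, all staked on one hot-fluoride aryne insertion;
- the oxa-Michael closure of A2: the only stereocentre would be set last, on a hindered, unactivated chalcone that cyclises slowly and reversibly, so the enantiomeric purity would depend on when the reaction is stopped;
- the four-fold acidic MOM cleavage of A3: it would expose the final, most precious material, with a geranyl chain flanked by two phenols, to conditions that invite chroman formation.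

**Plan of the new route**

Ring A is a phloroglucinol, the enol form of a cyclohexane-1,3,5-trione; its C6–C7–C8 segment with the chain on C6 is the carbon skeleton of (E)-geranylacetone (C3–C2–C1), and C4–C4a–C8a–O1 is a vinylogous ester, so ring A can be built by a [3+3] annulation on a preformed ring C.
Cuts: C5–C6 (Claisen) and C8–C8a (addition–elimination) give geranylacetone and a (2S)-2-aryl-2,3-dihydro-4H-pyran-4-one carrying C5 as an ester on C4a and a methylsulfanyl leaving group on C8a; O1–C8a and C4a–C8a lead back to CS2 and a δ-hydroxy-β-keto ester; C2–C3 leads to the aryl aldehyde and the bis-silyl dienolate of methyl acetoacetate.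
Rings arise in the order B (bought), C, A; ring A is formed aromatic from acyclic carbons, so no aromatic ring is geranylated or turned into an aryne.
The stereocentre is set in the first C–C bond formation as a carbinol whose C–O bond is not broken afterwards; no chalcone is cyclised.
The 5- and 7-hydroxyls are never protected and the two B-ring silyl ethers are removed by buffered fluoride, so no acid meets the geranyl chain.

Key step: step 4

Assumption: the catalyst formed from Ti(OiPr)4 and (S)-BINOL is taken to direct the dienolate to the Si face of the aryl aldehyde, as in related Ti(OiPr)4/BINOL-catalysed additions to aromatic aldehydes (otherwise (R)-BINOL would be used); (E)-geranylacetone and the bis-silyl dienolate of methyl acetoacetate are taken as bought.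

**Route**

Step 1
Reactants: 1 5-hydroxyvanillin (3,4-dihydroxy-5-methoxybenzaldehyde)
Product: 2 3-methoxy-4,5-bis(triisopropylsilyloxy)benzaldehyde
Conditions: TIPSOTf (2.4 equiv), 2,6-lutidine (3 equiv), CH2Cl2, 0 °C → rt
Reagents that add atoms: triisopropylsilyl trifluoromethanesulfonate, CC(C)[Si](OS(=O)(=O)C(F)(F)F)(C(C)C)C(C)C
Why: Standard O-silylation of both catechol hydroxyls; aryl TIPS ethers should tolerate the Lewis acid, carbonate and amide bases used later and are cleaved by fluoride without acid.

Step 2
Reactants: 2 3-methoxy-4,5-bis(triisopropylsilyloxy)benzaldehyde; 3 1-methoxy-1,3-bis(trimethylsilyloxy)buta-1,3-diene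
Product: 5 methyl (5S)-5-hydroxy-5-[3-methoxy-4,5-bis(triisopropylsilyloxy)phenyl]-3-oxopentanoate, via silylated aldol adduct 4 (not isolated)
Conditions: Ti(OiPr)4 (10 mol%), (S)-BINOL (10 mol%), 4 Å MS, THF, −78 °C → rt; then PPTS, MeOH, 0 °C
Reagents that add atoms: none
Why: Catalytic enantioselective vinylogous Mukaiyama aldol addition through the terminal carbon of the dienolate, in which the catalyst formed from Ti(OiPr)4 and (S)-BINOL is expected to block the Re face of the aldehyde so that the carbinol centre is formed as S, followed by mild methanolysis that removes the two trimethylsilyl groups but not the aryl TIPS ethers.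

Step 3
Reactants: 5 methyl (5S)-5-hydroxy-5-[3-methoxy-4,5-bis(triisopropylsilyloxy)phenyl]-3-oxopentanoate
Product: 7 methyl (2S)-2-[3-methoxy-4,5-bis(triisopropylsilyloxy)phenyl]-6-(methylsulfanyl)-4-oxo-3,4-dihydro-2H-pyran-5-carboxylate, via ketene dithioacetal 6 (not isolated)
Conditions: CS2 (1.2 equiv), K2CO3 (3 equiv), DMF, 0 °C; MeI (2.1 equiv), 0 °C → rt; then 40 °C
Reagents that add atoms: carbon disulfide, S=C=S; iodomethane, CI
Why: The β-keto ester enolate should add to CS2 and double S-methylation should give the α-oxo ketene dithioacetal 6 (a standard reaction of active methylene compounds), after which the δ-hydroxyl displaces one methylsulfanyl group by 6-endo-trig conjugate addition–elimination (the sulfur counterpart of the amide-acetal route from δ-hydroxy-β-keto esters to 2,3-dihydro-4H-pyran-4-ones), forming O1–C8a without touching the C–O bond at the stereocentre.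

Step 4
Reactants: 7 methyl (2S)-2-[3-methoxy-4,5-bis(triisopropylsilyloxy)phenyl]-6-(methylsulfanyl)-4-oxo-3,4-dihydro-2H-pyran-5-carboxylate; 8 (5E)-6,10-dimethylundeca-5,9-dien-2-one ((E)-geranylacetone)
Product: 12 (2S)-6-[(2E)-3,7-dimethylocta-2,6-dien-1-yl]-5,7-dihydroxy-2-[3-methoxy-4,5-bis(triisopropylsilyloxy)phenyl]-2,3-dihydro-4H-chromen-4-one, via lithium enolate 9 (not isolated), via pyranyl ketone 10 (not isolated), via triketone 11 (not isolated)
Conditions: 8 (2.2 equiv), LiN(iPr)2 (2.3 equiv), THF, −78 °C; 7, −78 → −30 °C; LiN(iPr)2 (2.3 equiv), −78 → 0 °C; AcOH, −78 °C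
Reagents that add atoms: none
Why: Proposed new method: the kinetic enolate 9, formed at the methyl group of 8, should add to C6 of the doubly activated cyclic ketene O,S-acetal 7 and expel methanethiolate (conjugate addition–elimination; closest known type: displacement of a methylsulfanyl group from α-oxo ketene dithioacetals by ketone enolates), which forms C8–C8a with C8a already at the oxidation level it has in the aromatic ring. The C8 methylene of 10 is at once deprotonated by the second equivalent of 9 to a vinylogous β-diketonate, which shields ring C because expulsion of O1 would now put a second negative charge on the same π system, and the further LiN(iPr)2 removes a proton from the C6 methylene to give a dianion that attacks the neighbouring ester through its terminal carbon in a 6-(enolendo)-exo-trig Claisen condensation (C5–C6), the laboratory counterpart of the polyketide Claisen cyclisation to acylphloroglucinols and of the consecutive Michael–Claisen synthesis of cyclohexane-1,3-diones from ketones and enoates. Loss of methoxide gives 11, the keto tautomer of a phloroglucinol, which aromatises by enolisation alone, so ring A is closed and aromatic in one flask without an oxidant. No stereocentre is formed: the 2S centre of 7 is carried through because the C2–O1 bond is not broken, provided that 7 is consumed by the enolate at low temperature before more base is added, since neutral 7 is the species prone to E1cB opening. The selectivity needed is regiochemical: C8 must come from the methyl and C6 from the methylene group of 8, which kinetic enolisation and the irreversible first step secure, so that the chain can only end at C6 between the two former carbonyl carbons. Ring closure must go through carbon onto the ester and not onto the C4 ketone or through the enolate oxygen, which the substrate secures because the aldol alternative would give a strained, reversible bridged aldolate with a bridgehead double bond, the dianion reacts at its terminal carbon, and only the Claisen path ends in an aromatic diphenoxide.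

Step 5
Reactants: 12 (2S)-6-[(2E)-3,7-dimethylocta-2,6-dien-1-yl]-5,7-dihydroxy-2-[3-methoxy-4,5-bis(triisopropylsilyloxy)phenyl]-2,3-dihydro-4H-chromen-4-one
Product: 13 (2S)-2-(3,4-dihydroxy-5-methoxyphenyl)-6-[(2E)-3,7-dimethylocta-2,6-dien-1-yl]-5,7-dihydroxy-2,3-dihydro-4H-chromen-4-one (CNP0110161.1)
Conditions: Bu4NF (2.4 equiv), AcOH (3 equiv), THF, 0 °C, argon; pH 6 phosphate buffer work-up
Reagents that add atoms: none
Why: Fluoride-mediated cleavage of the two aryl silyl ethers under acetic acid buffering, which keeps the medium too weakly basic for E1cB opening of ring C and free of mineral acid, so that the 2S centre and the geranyl olefins should persist.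

**Compound list**

1 | 5-hydroxyvanillin (3,4-dihydroxy-5-methoxybenzaldehyde) | COc1cc(C=O)cc(O)c1O | starting material
2 | 3-methoxy-4,5-bis(triisopropylsilyloxy)benzaldehyde | COc1cc(C=O)cc(O[Si](C(C)C)(C(C)C)C(C)C)c1O[Si](C(C)C)(C(C)C)C(C)C | intermediate
3 | 1-methoxy-1,3-bis(trimethylsilyloxy)buta-1,3-diene | C=C(O[Si](C)(C)C)C=C(OC)O[Si](C)(C)C | starting material
4 | (5S)-1-methoxy-5-[3-methoxy-4,5-bis(triisopropylsilyloxy)phenyl]-1,5-bis(trimethylsilyloxy)pent-1-en-3-one | COC(O[Si](C)(C)C)=CC(=O)C[C@H](O[Si](C)(C)C)c1cc(OC)c(O[Si](C(C)C)(C(C)C)C(C)C)c(O[Si](C(C)C)(C(C)C)C(C)C)c1 | intermediate (not isolated)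
5 | methyl (5S)-5-hydroxy-5-[3-methoxy-4,5-bis(triisopropylsilyloxy)phenyl]-3-oxopentanoate | COC(=O)CC(=O)C[C@H](O)c1cc(OC)c(O[Si](C(C)C)(C(C)C)C(C)C)c(O[Si](C(C)C)(C(C)C)C(C)C)c1 | intermediate
6 | methyl (5S)-2-[bis(methylsulfanyl)methylidene]-5-hydroxy-5-[3-methoxy-4,5-bis(triisopropylsilyloxy)phenyl]-3-oxopentanoate | COC(=O)C(=C(SC)SC)C(=O)C[C@H](O)c1cc(OC)c(O[Si](C(C)C)(C(C)C)C(C)C)c(O[Si](C(C)C)(C(C)C)C(C)C)c1 | intermediate (not isolated)
7 | methyl (2S)-2-[3-methoxy-4,5-bis(triisopropylsilyloxy)phenyl]-6-(methylsulfanyl)-4-oxo-3,4-dihydro-2H-pyran-5-carboxylate | COC(=O)C1=C(SC)O[C@@H](CC1=O)c1cc(OC)c(O[Si](C(C)C)(C(C)C)C(C)C)c(O[Si](C(C)C)(C(C)C)C(C)C)c1 | intermediate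
8 | (5E)-6,10-dimethylundeca-5,9-dien-2-one ((E)-geranylacetone) | CC(=O)CC/C=C(\C)CCC=C(C)C | starting material
9 | lithium (5E)-6,10-dimethylundeca-1,5,9-trien-2-olate | [Li]OC(=C)CC/C=C(\C)CCC=C(C)C | intermediate (not isolated)
10 | methyl (2S)-6-[(5E)-6,10-dimethyl-2-oxoundeca-5,9-dien-1-yl]-2-[3-methoxy-4,5-bis(triisopropylsilyloxy)phenyl]-4-oxo-3,4-dihydro-2H-pyran-5-carboxylate | COC(=O)C1=C(CC(=O)CC/C=C(\C)CCC=C(C)C)O[C@@H](CC1=O)c1cc(OC)c(O[Si](C(C)C)(C(C)C)C(C)C)c(O[Si](C(C)C)(C(C)C)C(C)C)c1 | intermediate (not isolated)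
11 | (2S)-6-[(2E)-3,7-dimethylocta-2,6-dien-1-yl]-2-[3-methoxy-4,5-bis(triisopropylsilyloxy)phenyl]-2,3-dihydro-4H-chromene-4,5,7(6H,8H)-trione | COc1cc([C@@H]2CC(=O)C3=C(CC(=O)C(C/C=C(\C)CCC=C(C)C)C3=O)O2)cc(O[Si](C(C)C)(C(C)C)C(C)C)c1O[Si](C(C)C)(C(C)C)C(C)C | intermediate (not isolated)
12 | (2S)-6-[(2E)-3,7-dimethylocta-2,6-dien-1-yl]-5,7-dihydroxy-2-[3-methoxy-4,5-bis(triisopropylsilyloxy)phenyl]-2,3-dihydro-4H-chromen-4-one | COc1cc([C@@H]2CC(=O)c3c(cc(O)c(C/C=C(\C)CCC=C(C)C)c3O)O2)cc(O[Si](C(C)C)(C(C)C)C(C)C)c1O[Si](C(C)C)(C(C)C)C(C)C | intermediate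
13 | (2S)-2-(3,4-dihydroxy-5-methoxyphenyl)-6-[(2E)-3,7-dimethylocta-2,6-dien-1-yl]-5,7-dihydroxy-2,3-dihydro-4H-chromen-4-one (CNP0110161.1) | COc1cc([C@@H]2CC(=O)c3c(cc(O)c(C/C=C(\C)CCC=C(C)C)c3O)O2)cc(O)c1O | target

**Step count and risks**

Total steps: 5. Longest linear sequence: 5 (1 → 2 → 5 → 7 → 12 → 13).

Steps most likely to fail:

1. Step 4 (proposed new method). What may go wrong: proton transfer from C3 of 7 to the enolate followed by E1cB opening of ring C and loss of enantiomeric purity; equilibration of the enolate to its internal regioisomer, which would deliver the chain to C8; or ring closure through the enolate oxygen instead of through carbon. The fallback uses known reaction types, sets out from 5 and comes back to the route at 12; ring A is carried in saturated form and aromatised late. N,N-Dimethylformamide dimethyl acetal and then BF3·OEt2 in CH2Cl2 should convert 5 into methyl (2S)-2-[3-methoxy-4,5-bis(triisopropylsilyloxy)phenyl]-4-oxo-3,4-dihydro-2H-pyran-5-carboxylate F1 as an alkylidene β-keto ester. Conjugate addition of the lithium enolate 9 to F1 in THF at −78 °C should give methyl (6S)-2-[(5E)-6,10-dimethyl-2-oxoundeca-5,9-dien-1-yl]-6-[3-methoxy-4,5-bis(triisopropylsilyloxy)phenyl]-4-oxooxane-3-carboxylate F2 as a mixture of epimers at C2 and C3. NaOMe in MeOH should close F2 by Claisen condensation, as in the consecutive Michael–Claisen synthesis of cyclohexane-1,3-diones, to the 4a,8a-dihydro derivative of 11, (2S)-6-[(2E)-3,7-dimethylocta-2,6-dien-1-yl]-2-[3-methoxy-4,5-bis(triisopropylsilyloxy)phenyl]-4a,8a-dihydro-2H-chromene-4,5,7(3H,6H,8H)-trione F3 as a mixture of epimers. DDQ (1.0 equiv) in dioxane at rt should dehydrogenate F3 across C4a–C8a to 11, which should enolise to 12; the enolised triketone is expected to be oxidised well before the geranyl chain. In F2 and F3 O1 sits on a saturated carbon and is a poor leaving group, so C2 should not be at risk in the basic steps.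

2. Step 3. What may go wrong: lactonisation of the free hydroxyl onto the ester, β-elimination of water to a styryl ketone, or reversible opening of ring C in the basic medium with erosion of enantiomeric purity. The fallback sets out from 5 and comes back at 7; the hydroxyl is absent during the basic thioacetalisation, and ring closure becomes a separate operation. TESCl and imidazole in DMF should convert 5 into methyl (5S)-5-[3-methoxy-4,5-bis(triisopropylsilyloxy)phenyl]-3-oxo-5-(triethylsilyloxy)pentanoate F4 as the protected aldol. NaH, CS2 and MeI in THF at 0 °C should convert F4 into methyl (5S)-2-[bis(methylsulfanyl)methylidene]-5-[3-methoxy-4,5-bis(triisopropylsilyloxy)phenyl]-3-oxo-5-(triethylsilyloxy)pentanoate F5 by way of the sodium enolate. PPTS in MeOH at 0 °C should free the hydroxyl of F5 to give 6 while the aryl TIPS ethers remain. Cyclisation of purified 6 with catalytic DBU in CH2Cl2 at rt should give 7, with the enantiomeric purity to be checked by chiral HPLC.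

3. Step 2. What may go wrong: poor facial selectivity with the hindered, electron-rich aldehyde, or induction in the opposite sense. The fallback sets out from 2 and comes back at 5; the stereocentre is set by hydrogenation of a ketone instead of by C–C bond formation. Roskamp homologation of 2 with ethyl diazoacetate and NbCl5 (5 mol%) in CH2Cl2 should give ethyl 3-[3-methoxy-4,5-bis(triisopropylsilyloxy)phenyl]-3-oxopropanoate F6 with loss of dinitrogen. Noyori asymmetric hydrogenation of F6 with [RuCl(p-cymene)((R)-BINAP)]Cl (a complex of divalent ruthenium) under H2 in EtOH should give ethyl (3S)-3-hydroxy-3-[3-methoxy-4,5-bis(triisopropylsilyloxy)phenyl]propanoate F7 with the S configuration, the sense being taken from benzoylacetates. Crossed Claisen condensation of F7 with excess lithium enolate of methyl acetate (LiN(iPr)2, MeOAc, THF, −78 → −30 °C) should give 5.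

**Further compounds**

F1 | step 4 | methyl (2S)-2-[3-methoxy-4,5-bis(triisopropylsilyloxy)phenyl]-4-oxo-3,4-dihydro-2H-pyran-5-carboxylate | COC(=O)C1=CO[C@@H](CC1=O)c1cc(OC)c(O[Si](C(C)C)(C(C)C)C(C)C)c(O[Si](C(C)C)(C(C)C)C(C)C)c1
F2 | step 4 | methyl (6S)-2-[(5E)-6,10-dimethyl-2-oxoundeca-5,9-dien-1-yl]-6-[3-methoxy-4,5-bis(triisopropylsilyloxy)phenyl]-4-oxooxane-3-carboxylate (epimers at C2 and C3) | COC(=O)C1C(CC(=O)CC/C=C(\C)CCC=C(C)C)O[C@@H](CC1=O)c1cc(OC)c(O[Si](C(C)C)(C(C)C)C(C)C)c(O[Si](C(C)C)(C(C)C)C(C)C)c1
F3 | step 4 | (2S)-6-[(2E)-3,7-dimethylocta-2,6-dien-1-yl]-2-[3-methoxy-4,5-bis(triisopropylsilyloxy)phenyl]-4a,8a-dihydro-2H-chromene-4,5,7(3H,6H,8H)-trione (epimers at C4a, C6 and C8a) | COc1cc([C@@H]2CC(=O)C3C(CC(=O)C(C/C=C(\C)CCC=C(C)C)C3=O)O2)cc(O[Si](C(C)C)(C(C)C)C(C)C)c1O[Si](C(C)C)(C(C)C)C(C)C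
F4 | step 3 | methyl (5S)-5-[3-methoxy-4,5-bis(triisopropylsilyloxy)phenyl]-3-oxo-5-(triethylsilyloxy)pentanoate | COC(=O)CC(=O)C[C@H](O[Si](CC)(CC)CC)c1cc(OC)c(O[Si](C(C)C)(C(C)C)C(C)C)c(O[Si](C(C)C)(C(C)C)C(C)C)c1
F5 | step 3 | methyl (5S)-2-[bis(methylsulfanyl)methylidene]-5-[3-methoxy-4,5-bis(triisopropylsilyloxy)phenyl]-3-oxo-5-(triethylsilyloxy)pentanoate | COC(=O)C(=C(SC)SC)C(=O)C[C@H](O[Si](CC)(CC)CC)c1cc(OC)c(O[Si](C(C)C)(C(C)C)C(C)C)c(O[Si](C(C)C)(C(C)C)C(C)C)c1
F6 | step 2 | ethyl 3-[3-methoxy-4,5-bis(triisopropylsilyloxy)phenyl]-3-oxopropanoate | CCOC(=O)CC(=O)c1cc(OC)c(O[Si](C(C)C)(C(C)C)C(C)C)c(O[Si](C(C)C)(C(C)C)C(C)C)c1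
F7 | step 2 | ethyl (3S)-3-hydroxy-3-[3-methoxy-4,5-bis(triisopropylsilyloxy)phenyl]propanoate | CCOC(=O)C[C@H](O)c1cc(OC)c(O[Si](C(C)C)(C(C)C)C(C)C)c(O[Si](C(C)C)(C(C)C)C(C)C)c1
A1 | direct plan | 4-geranyl-3,5-bis(methoxymethoxy)-2-(trimethylsilyl)phenyl trifluoromethanesulfonate | C[Si](C)(C)c1c(OS(=O)(=O)C(F)(F)F)cc(OCOC)c(C/C=C(\C)CCC=C(C)C)c1OCOC
A2 | direct plan | (E)-1-[3-geranyl-6-hydroxy-2,4-bis(methoxymethoxy)phenyl]-3-[3-methoxy-4,5-bis(methoxymethoxy)phenyl]prop-2-en-1-one | COc1cc(/C=C/C(=O)c2c(O)cc(OCOC)c(C/C=C(\C)CCC=C(C)C)c2OCOC)cc(OCOC)c1OCOC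
A3 | direct plan | (2S)-6-geranyl-5,7-bis(methoxymethoxy)-2-[3-methoxy-4,5-bis(methoxymethoxy)phenyl]chroman-4-one | COc1cc([C@@H]2CC(=O)c3c(cc(OCOC)c(C/C=C(\C)CCC=C(C)C)c3OCOC)O2)cc(OCOC)c1OCOC
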